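**Plan**

- Numbering used throughout: C1=C2 is the vinyl group on C3; the oxane is O–C3–C4–C5–C6(Br)–C7; C8–C9 is the ethylene link; C10–C15 is the six-membered carbocycle of the 7-oxabicyclo[2.2.1]heptane, whose oxygen joins C11 and C14; C16 is the methyl on C15.
- Retrosynthesis: first O–C7 and C6–Br are cut (bromoetherification of a C3 carbinol onto an (E)-C6=C7 alkene), then C8–C9 (alkylation of a C9 sulfone with a C8 allylic bromide), then O–C11 and C10–C15 of the bicycle in one cut.
- Feature behind the last cut: C15 is a CH(CH3) directly on the oxygen-bearing C14, and C11 is a tertiary ether carbon facing C14 across the ring C10–C15. A vinyl carbinol (C16=C15–C14–O) two methylenes away from an (E)-C11(Me)=C10 alkene therefore holds the whole bicycle: H• to C16 gives a C15 radical that closes 6-endo onto C10, and the C11 centre left behind is oxidized and taken by the C14 oxygen.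
- Forward: (S)-linalool supplies both halves. The right half (ozonolysis, alkyne homologation, carboalumination, sulfone) is bicyclized first, the left half (allylic oxidation, bromide) is joined at C8–C9, and the oxane is closed last.
- Stereochemistry: C3 and C14 come from (S)-linalool; C10, C11 and C15 from the chair transition state of the key step and the E geometry set by the carboalumination; C6 and C7 from anti addition to the (E)-C6=C7 alkene.

Key step: step 6

Assumption: (S)-(+)-linalool of high enantiomeric purity is taken as commercially available; both C3 and C14 of the target map onto its carbinol carbon.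

**Route**

Step 1
Reactants: 1 (S)-(+)-linalool
Product: 2 triethyl{[(3S)-3,7-dimethylocta-1,6-dien-3-yl]oxy}silane
Conditions: TESOTf, 2,6-lutidine, CH2Cl2, −78 → 0 °C
Reagents that add atoms: triethylsilyl trifluoromethanesulfonate, CC[Si](CC)(CC)OS(=O)(=O)C(F)(F)F
Why: Silyl ether formation with a silyl triflate works on hindered tertiary alcohols and leaves the stereocentre untouched; the ether later protects the left half and serves as the oxygen nucleophile of the key step in the right half.

Step 2
Reactants: 2 triethyl{[(3S)-3,7-dimethylocta-1,6-dien-3-yl]oxy}silane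
Product: 3 (4S)-4-methyl-4-(triethylsilyloxy)hex-5-enal
Conditions: O3 (1 equiv, Sudan Red 7B end-point), CH2Cl2, −78 °C; then Me2S, −78 °C → rt
Reagents that add atoms: ozone, [O-][O+]=O
Why: Ozonolysis with reductive work-up should cleave only the electron-rich trisubstituted alkene, which reacts with ozone far faster than the monosubstituted vinyl group next to the silyloxy carbon.

Step 3
Reactants: 3 (4S)-4-methyl-4-(triethylsilyloxy)hex-5-enal
Product: 4 triethyl{[(3S)-3-methylhept-1-en-6-yn-3-yl]oxy}silane
Conditions: dimethyl (1-diazo-2-oxopropyl)phosphonate, K2CO3, MeOH, 0 °C → rt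
Reagents that add atoms: dimethyl (1-diazo-2-oxopropyl)phosphonate, CC(=O)C(=[N+]=[N-])P(=O)(OC)OC
Why: Ohira–Bestmann homologation turns the aldehyde into the terminal alkyne under mild carbonate conditions that leave the silyl ether and the quaternary stereocentre alone.

Step 4
Reactants: 4 triethyl{[(3S)-3-methylhept-1-en-6-yn-3-yl]oxy}silane
Product: 7 (2E,6S)-3,6-dimethyl-6-(triethylsilyloxy)octa-2,7-dien-1-ol, via alkenyldimethylalane 5 (not isolated), via lithium alkenylalanate 6 (not isolated)
Conditions: Me3Al, Cp2ZrCl2 (cat.), CH2Cl2, 0 °C → rt; volatiles removed; n-BuLi, hexane, 0 °C; (CH2O)n, THF, rt; aq. Rochelle salt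
Reagents that add atoms: trimethylaluminium, C[Al](C)C; formaldehyde (from paraformaldehyde), C=O
Why: Negishi carboalumination adds methyl and aluminium syn across the terminal alkyne (methyl to the internal carbon) and the derived alanate adds to formaldehyde with retention, which fixes the E geometry of the trisubstituted alkene; the vinyl group is inert to methylalumination under these conditions.

Step 5
Reactants: 7 (2E,6S)-3,6-dimethyl-6-(triethylsilyloxy)octa-2,7-dien-1-ol
Product: 9 triethyl{[(3S,6E)-3,6-dimethyl-8-(phenylsulfonyl)octa-1,6-dien-3-yl]oxy}silane, via allylic mesylate 8 (not isolated)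
Conditions: MsCl, Et3N, CH2Cl2, −20 °C; then PhSO2Na, Bu4NI (cat.), DMF, rt
Reagents that add atoms: sodium benzenesulfinate, [Na+].[O-]S(=O)c1ccccc1
Why: Mesylation of the primary allylic alcohol and SN2 displacement by the sulfur of the sulfinate (allylic sulfone synthesis) should keep the E geometry and not touch the tertiary silyl ether.

Step 6
Reactants: 9 triethyl{[(3S,6E)-3,6-dimethyl-8-(phenylsulfonyl)octa-1,6-dien-3-yl]oxy}silane
Product: 10 (1R,2R,3R,4S)-1,3,4-trimethyl-2-[(phenylsulfonyl)methyl]-7-oxabicyclo[2.2.1]heptane (2-endo arm, 3-exo methyl)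
Conditions: Co(salen) (cat.; salen = N,N'-bis(3,5-di-tert-butylsalicylidene)cyclohexane-1,2-diaminate, C36H52N2O2), N-fluoro-2,4,6-trimethylpyridinium triflate, PhSiH3, PhCF3, 0 °C → rt
Reagents that add atoms: none
Why: Proposed new method: the cobalt hydride formed from the divalent cobalt salen complex, the N-fluoropyridinium oxidant and the silane should give a hydrogen atom to C16 of the vinyl group, the secondary C15 radical should add 6-endo-trig to C10 of the (E)-alkene (closing the carbocycle C10–C15), and the tertiary C11 radical should be oxidized by trivalent cobalt to the cation, which the C14 silyloxy oxygen takes in a transannular 1,4-closure through the boat (closing both oxolane rings at once) with loss of the silyl group. The closest known reaction types are the cobalt-hydride-initiated radical cyclization of polyenes with 6-endo closure onto C(Me)=CH alkenes and the cobalt-catalysed radical–polar crossover hydroalkoxylation of alkenes by free or silyl-protected hydroxyl groups; their union in one event that starts at a vinyl carbinol and ends in a bridged ether has not been shown. C15 and C10 are set in the chair transition state of the 6-endo closure, in which the C14 methyl, the C15 methyl and the C10 sulfonylmethyl arm (trans to C12 in the E-alkene) are equatorial and only the smaller silyloxy group is axial, so that the C15 methyl ends syn and the C10 arm anti to the oxygen bridge (15R, 10R); C11 (R) follows from C14, because the tethered oxygen can reach only one face of the cation. The step needs hydrogen-atom transfer to the vinyl group and not to the trisubstituted alkene (secured by the bulk of the salen catalyst), 6-endo and not 5-exo closure (secured by the methyl group on C11, which hinders attack there and makes the 6-endo radical tertiary), ring closure before oxidation of the C15 radical (the silyl ether removes the free hydroxyl that could otherwise close an epoxide), and ether closure before loss of a proton (alkenes formed by elimination can re-enter through the cobalt hydride).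

Step 7
Reactants: 2 triethyl{[(3S)-3,7-dimethylocta-1,6-dien-3-yl]oxy}silane
Product: 11 (2E,6S)-2,6-dimethyl-6-(triethylsilyloxy)octa-2,7-dien-1-ol
Conditions: SeO2 (cat.), t-BuOOH, salicylic acid (cat.), CH2Cl2, rt
Reagents that add atoms: tert-butyl hydroperoxide, CC(C)(C)OO (terminal oxidant; the oxygen is passed on by selenium dioxide, O=[Se]=O)
Why: Catalytic SeO2 allylic oxidation (ene reaction, then [2,3]-shift) takes the methyl group trans to the chain on the disubstituted end of the trisubstituted alkene and so gives the (E)-allylic alcohol; the vinyl group has no allylic hydrogen.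

Step 8
Reactants: 11 (2E,6S)-2,6-dimethyl-6-(triethylsilyloxy)octa-2,7-dien-1-ol
Product: 12 triethyl{[(3S,6E)-8-bromo-3,7-dimethylocta-1,6-dien-3-yl]oxy}silane
Conditions: CBr4, PPh3, 2,6-lutidine, CH2Cl2, −20 → 0 °C
Reagents that add atoms: carbon tetrabromide, BrC(Br)(Br)Br
Why: Appel bromination of the primary allylic alcohol proceeds by SN2 at low temperature, which keeps the E geometry and avoids allylic transposition.

Step 9
Reactants: 10 (1R,2R,3R,4S)-1,3,4-trimethyl-2-[(phenylsulfonyl)methyl]-7-oxabicyclo[2.2.1]heptane; 12 triethyl{[(3S,6E)-8-bromo-3,7-dimethylocta-1,6-dien-3-yl]oxy}silane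
Product: 14 (3S,6E)-3,7-dimethyl-9-(phenylsulfonyl)-9-[(1R,2R,3R,4S)-1,3,4-trimethyl-7-oxabicyclo[2.2.1]heptan-2-yl]-3-(triethylsilyloxy)nona-1,6-diene (both C9 epimers), via lithiated sulfone 13 (not isolated)
Conditions: n-BuLi, THF, −78 °C; then 12, DMPU, −78 → −20 °C
Reagents that add atoms: none
Why: Alkylation of the α-sulfonyl carbanion with the primary allylic bromide (SN2 at the allylic terminus) forms C8–C9; the new sulfone-bearing centre is removed in the next step, so its configuration does not matter.

Step 10
Reactants: 14 (3S,6E)-3,7-dimethyl-9-(phenylsulfonyl)-9-[(1R,2R,3R,4S)-1,3,4-trimethyl-7-oxabicyclo[2.2.1]heptan-2-yl]-3-(triethylsilyloxy)nona-1,6-diene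
Product: 15 (3S,6E)-3,7-dimethyl-9-[(1R,2R,3R,4S)-1,3,4-trimethyl-7-oxabicyclo[2.2.1]heptan-2-yl]-3-(triethylsilyloxy)nona-1,6-diene
Conditions: Na(Hg), Na2HPO4, MeOH/THF, −20 °C → rt
Reagents that add atoms: none
Why: Reductive desulfonylation with sodium amalgam (electron transfer, loss of sulfinate, protonation by methanol) replaces the sulfonyl group by hydrogen without touching the alkenes, the silyl ether or the bicycle.

Step 11
Reactants: 15 (3S,6E)-3,7-dimethyl-9-[(1R,2R,3R,4S)-1,3,4-trimethyl-7-oxabicyclo[2.2.1]heptan-2-yl]-3-(triethylsilyloxy)nona-1,6-diene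
Product: 16 (3S,6E)-3,7-dimethyl-9-[(1R,2R,3R,4S)-1,3,4-trimethyl-7-oxabicyclo[2.2.1]heptan-2-yl]nona-1,6-dien-3-ol
Conditions: TBAF, THF, rt → 40 °C
Reagents that add atoms: none
Why: Fluoride cleavage of the tertiary triethylsilyl ether frees the C3 hydroxyl needed as the nucleophile of the last step and affects no stereocentre.

Step 12
Reactants: 16 (3S,6E)-3,7-dimethyl-9-[(1R,2R,3R,4S)-1,3,4-trimethyl-7-oxabicyclo[2.2.1]heptan-2-yl]nona-1,6-dien-3-ol
Product: 17 dactylopyranoid
Conditions: TBCO, MeNO2, 0 °C → rt, dark
Reagents that add atoms: 2,4,4,6-tetrabromocyclohexa-2,5-dien-1-one (TBCO), O=C1C(Br)=CC(Br)(Br)C=C1Br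
Why: In this bromoetherification the bromonium ion forms at the trisubstituted C6=C7 alkene (more nucleophilic than the vinyl group) and the C3 hydroxyl opens it at the tertiary C7 in a 6-endo chair closure, so Br and O add anti across the E-alkene; the two alkene faces differ only in whether the C3 methyl or the C3 vinyl group is axial in that chair, so the target (6R,7S) should form together with its 6,7-bis-epimer and must be separated from it by chromatography.

**Compound list**

1 | (S)-(+)-linalool, (3S)-3,7-dimethylocta-1,6-dien-3-ol | C=C[C@@](C)(O)CCC=C(C)C | starting material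
2 | triethyl{[(3S)-3,7-dimethylocta-1,6-dien-3-yl]oxy}silane | C=C[C@@](C)(O[Si](CC)(CC)CC)CCC=C(C)C | intermediate
3 | (4S)-4-methyl-4-(triethylsilyloxy)hex-5-enal | C=C[C@@](C)(O[Si](CC)(CC)CC)CCC=O | intermediate
4 | triethyl{[(3S)-3-methylhept-1-en-6-yn-3-yl]oxy}silane | C=C[C@@](C)(O[Si](CC)(CC)CC)CCC#C | intermediate
5 | dimethyl[(1E,5S)-2,5-dimethyl-5-(triethylsilyloxy)hepta-1,6-dien-1-yl]alumane | C=C[C@@](C)(O[Si](CC)(CC)CC)CC/C(C)=C/[Al](C)C | intermediate (not isolated)
6 | lithium butyl(dimethyl)[(1E,5S)-2,5-dimethyl-5-(triethylsilyloxy)hepta-1,6-dien-1-yl]aluminate | [Li+].C=C[C@@](C)(O[Si](CC)(CC)CC)CC/C(C)=C/[Al-](C)(C)CCCC | intermediate (not isolated)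
7 | (2E,6S)-3,6-dimethyl-6-(triethylsilyloxy)octa-2,7-dien-1-ol | C=C[C@@](C)(O[Si](CC)(CC)CC)CC/C(C)=C/CO | intermediate
8 | (2E,6S)-3,6-dimethyl-6-(triethylsilyloxy)octa-2,7-dien-1-yl methanesulfonate | C=C[C@@](C)(O[Si](CC)(CC)CC)CC/C(C)=C/COS(C)(=O)=O | intermediate (not isolated)
9 | triethyl{[(3S,6E)-3,6-dimethyl-8-(phenylsulfonyl)octa-1,6-dien-3-yl]oxy}silane | C=C[C@@](C)(O[Si](CC)(CC)CC)CC/C(C)=C/CS(=O)(=O)c1ccccc1 | intermediate
10 | (1R,2R,3R,4S)-1,3,4-trimethyl-2-[(phenylsulfonyl)methyl]-7-oxabicyclo[2.2.1]heptane (2-endo arm, 3-exo methyl) | O=S(=O)(c1ccccc1)C[C@@H]2[C@@H](C)[C@]3(C)CC[C@@]2(C)O3 | intermediate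
11 | (2E,6S)-2,6-dimethyl-6-(triethylsilyloxy)octa-2,7-dien-1-ol | C=C[C@@](C)(O[Si](CC)(CC)CC)CC/C=C(\C)CO | intermediate
12 | triethyl{[(3S,6E)-8-bromo-3,7-dimethylocta-1,6-dien-3-yl]oxy}silane | C=C[C@@](C)(O[Si](CC)(CC)CC)CC/C=C(\C)CBr | intermediate
13 | α-lithio derivative of sulfone 10 | [Li]C(S(=O)(=O)c1ccccc1)[C@@H]2[C@@H](C)[C@]3(C)CC[C@@]2(C)O3 | intermediate (not isolated)
14 | (3S,6E)-3,7-dimethyl-9-(phenylsulfonyl)-9-[(1R,2R,3R,4S)-1,3,4-trimethyl-7-oxabicyclo[2.2.1]heptan-2-yl]-3-(triethylsilyloxy)nona-1,6-diene (both C9 epimers) | C=C[C@@](C)(O[Si](CC)(CC)CC)CC/C=C(\C)CC(S(=O)(=O)c1ccccc1)[C@@H]2[C@@H](C)[C@]3(C)CC[C@@]2(C)O3 | intermediate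
15 | (3S,6E)-3,7-dimethyl-9-[(1R,2R,3R,4S)-1,3,4-trimethyl-7-oxabicyclo[2.2.1]heptan-2-yl]-3-(triethylsilyloxy)nona-1,6-diene | C=C[C@@](C)(O[Si](CC)(CC)CC)CC/C=C(\C)CC[C@@H]2[C@@H](C)[C@]3(C)CC[C@@]2(C)O3 | intermediate
16 | (3S,6E)-3,7-dimethyl-9-[(1R,2R,3R,4S)-1,3,4-trimethyl-7-oxabicyclo[2.2.1]heptan-2-yl]nona-1,6-dien-3-ol | C=C[C@@](C)(O)CC/C=C(\C)CC[C@@H]2[C@@H](C)[C@]3(C)CC[C@@]2(C)O3 | intermediate
17 | dactylopyranoid, (2S,3R,6S)-3-bromo-6-ethenyl-2,6-dimethyl-2-{2-[(1R,2R,3R,4S)-1,3,4-trimethyl-7-oxabicyclo[2.2.1]heptan-2-yl]ethyl}oxane | C=C[C@]1(C)CC[C@@H](Br)[C@](C)(CC[C@@H]2[C@@H](C)[C@]3(C)CC[C@@]2(C)O3)O1 | target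

**Step count and risks**

Total step count: 12. Longest linear sequence: 10 steps (steps 1, 2, 3, 4, 5, 6, 9, 10, 11, 12).

Steps most likely to fail:

1. Step 6 (proposed new method). Three things may go wrong. The first (secondary) radical may be oxidized before it has closed the carbocycle. The C11 cation may lose a proton before the hindered silyloxy oxygen reaches it, which would give open-chain or monocyclic alkenes instead of the bridged ether. Weak discrimination between the two chairs would erode the C10/C15 configuration. The fallback uses known chemistry, sets out from 9 and returns at 10. Without oxidant, Co(salen)Cl (trivalent cobalt, cat.) and PhSiH3 (cat.) in benzene would run only the hydrogen-atom-transfer radical cycloisomerization (same chair, same 6-endo closure, the tertiary radical returning a hydrogen atom to cobalt). This would give triethyl{[(1S,2R,3R)-1,2-dimethyl-4-methylidene-3-[(phenylsulfonyl)methyl]cyclohexyl]oxy}silane F1. TBAF in THF would give (1S,2R,3R)-1,2-dimethyl-4-methylidene-3-[(phenylsulfonyl)methyl]cyclohexan-1-ol F2. A catalytic sulfonic acid (CSA, CH2Cl2) would then add the tertiary hydroxyl across the exocyclic alkene at its substituted carbon in the transannular 1,4-sense, as in the acid closure of 4-hydroxy-p-menthenes to 1,4-cineoles, and deliver 10.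

2. Step 12. The bromonium ion may be diverted (loss of a proton to allylic bromides, capture by the ether oxygen of the bicycle) and the two alkene faces are poorly discriminated, so little oxane of the right configuration may result. The fallback sets out from 16 and returns at 17. Hg(OCOCF3)2 in MeNO2 would close the oxane by reversible anti oxymercuration, which has no proton-loss channel, and exchange with aqueous KBr would give bromo{(2S,3R,6S)-6-ethenyl-2,6-dimethyl-2-{2-[(1R,2R,3R,4S)-1,3,4-trimethyl-7-oxabicyclo[2.2.1]heptan-2-yl]ethyl}oxan-3-yl}mercury F3. Brominative demercuration under polar conditions (Br2, LiBr, pyridine, 0 °C, dark), which replaces mercury by bromine with retention, would give 17. The face problem is not removed by this; in either variant the unwanted anti-adduct can be returned to 16 by reductive β-elimination with zinc.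

3. Step 2. Ozone may go on to attack the vinyl group once the trisubstituted alkene is consumed (loss of chemoselectivity by over-oxidation). The fallback sets out from 2 and returns at 3. mCPBA (CH2Cl2, NaHCO3, 0 °C) would epoxidize only the trisubstituted alkene to triethyl{[(3S)-5-(3,3-dimethyloxiran-2-yl)-3-methylpent-1-en-3-yl]oxy}silane F4; the silyl ether prevents closure to linalool oxides. H5IO6 in THF/Et2O at 0 °C would cleave the epoxide to aldehyde 3.

Further compounds
F1 | step 6 | triethyl{[(1S,2R,3R)-1,2-dimethyl-4-methylidene-3-[(phenylsulfonyl)methyl]cyclohexyl]oxy}silane | O=S(=O)(c1ccccc1)C[C@@H]2[C@@H](C)[C@@](C)(O[Si](CC)(CC)CC)CCC2=C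
F2 | step 6 | (1S,2R,3R)-1,2-dimethyl-4-methylidene-3-[(phenylsulfonyl)methyl]cyclohexan-1-ol | O=S(=O)(c1ccccc1)C[C@@H]2[C@@H](C)[C@@](C)(O)CCC2=C
F3 | step 12 | bromo{(2S,3R,6S)-6-ethenyl-2,6-dimethyl-2-{2-[(1R,2R,3R,4S)-1,3,4-trimethyl-7-oxabicyclo[2.2.1]heptan-2-yl]ethyl}oxan-3-yl}mercury | C=C[C@]1(C)CC[C@@H]([Hg]Br)[C@](C)(CC[C@@H]2[C@@H](C)[C@]3(C)CC[C@@]2(C)O3)O1
F4 | step 2 | triethyl{[(3S)-5-(3,3-dimethyloxiran-2-yl)-3-methylpent-1-en-3-yl]oxy}silane (both epoxide epimers) | C=C[C@@](C)(O[Si](CC)(CC)CC)CCC1OC1(C)C
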